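**Retrosynthetic overview**
1. The target comes from one final operation on a fully protected macrocyclic biaryl. It removes nine O-benzyl groups, four ring A bromines and one O–Si–O bridge.
2. The key disconnection is the ring B–ring B biaryl bond, C6' of the epicatechin half to C2' of the epigallocatechin half. It is made by anodic dehydrogenative coupling inside a silicon-tethered heterodimer, which closes a temporary 11-membered ring, the only ring formed in the route.
3. The coupling substrate comes from fourfold NBS blocking of C6/C8 on both rings A of the tethered dimer. The dimer comes from joining the two free 3-OH groups with iPr2SiCl2.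
4. The monomers come from phenol O-benzylation of (−)-epicatechin and (−)-epigallocatechin. These supply rings A, B and C of both halves and all four stereocentres (2R,3R twice).

Assumption: the SMILES fixes four carbon stereocentres (all R) but gives no descriptor for the biaryl axis. The axis is therefore taken as the chiral tether delivers it and is assigned by ECD. Both tea flavan-3-ols are taken as bulk commercial isolates.

**Step 1**
Reactants: 1 (−)-epicatechin, (2R,3R)-2-(3,4-dihydroxyphenyl)chromane-3,5,7-triol
Product: 2 tetra-O-benzyl-(−)-epicatechin (benzyl ethers on O5/O7/O3'/O4'; 3-OH free; 2R,3R)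
Conditions: BnBr (4.4 equiv), K2CO3 (5 equiv), DMF, Ar, 0 °C to rt, 20 h
Reagents that add atoms: benzyl bromide, BrCc1ccccc1
Why: Williamson ether synthesis; carbonate deprotonates only the four phenols and not the secondary 3-OH, and at or below rt under argon C2 does not epimerise, so both bought stereocentres pass through untouched.

**Step 2**
Reactants: 3 (−)-epigallocatechin, (2R,3R)-2-(3,4,5-trihydroxyphenyl)chromane-3,5,7-triol
Product: 4 penta-O-benzyl-(−)-epigallocatechin (benzyl ethers on O5/O7/O3'/O4'/O5'; 3-OH free; 2R,3R)
Conditions: BnBr (5.5 equiv), K2CO3 (6 equiv), degassed DMF, Ar, 0 °C to rt, 20 h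
Reagents that add atoms: benzyl bromide, BrCc1ccccc1
Why: Williamson ether synthesis as in step 1; strict exclusion of air keeps the pyrogallol ring from autoxidising before it is capped, and no stereocentre is involved.

**Step 3**
Reactants: 2 tetra-O-benzyl-(−)-epicatechin; 4 penta-O-benzyl-(−)-epigallocatechin
Product: 6 diisopropylsilylene-bridged heterodimer (O3 of the epicatechin unit–Si(iPr)2–O3 of the epigallocatechin unit; nine benzyl ethers; all four centres R), via chlorosilane 5 (not isolated)
Conditions: iPr2SiCl2 (1.1 equiv), imidazole, CH2Cl2, −20 °C, slow addition of 2; then 4 (1.0 equiv), imidazole, DMAP (cat.), CH2Cl2–DMF, 40 °C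
Reagents that add atoms: dichlorodiisopropylsilane, CC(C)[Si](Cl)(Cl)C(C)C
Why: Temporary silicon tether by sequential substitution at silicon; the first Si–Cl bond is displaced fast, while the hindered alkoxychlorosilane 5 reacts only slowly with more 2 and so remains for 4, and only O–H bonds change, so the stereocentres are untouched.

**Step 4**
Reactants: 6 diisopropylsilylene-bridged heterodimer
Product: 7 tethered tetrabromide (Br at C6 and C8 of both rings A; rings B unchanged; all four centres R)
Conditions: NBS (4.2 equiv), CH2Cl2, dark, −40 °C to rt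
Reagents that add atoms: N-bromosuccinimide, O=C1CCC(=O)N1Br
Why: Electrophilic aromatic bromination; the phloroglucinol-type C6 and C8 positions carry three activating oxygens and react far faster than any ring B carbon, so one operation blocks and electronically deactivates both rings A, and NBS releases only neutral succinimide, which spares the silylene acetal.

**Step 5**
Reactants: 7 tethered tetrabromide
Product: 8 macrocyclic biaryl (new bond C6' of the epicatechin ring B to C2' of the epigallocatechin ring B; 11-membered ring through O–Si–O; nine benzyl ethers; four Br; all four centres R)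
Conditions: BDD anode, Pt cathode, undivided cell, Bu3MeN·O3SOMe (0.1 M), HFIP–CH2Cl2 (1:1), 2 mM, 1.5 mA cm−2, 2.3 F mol−1, 0 °C
Reagents that add atoms: none
Why: Proposed new method: a silicon-tethered anodic dehydrogenative aryl–aryl coupling of two flavan-3-ol rings B, in which the brominated rings A are blocked and harder to oxidise, so the first electron leaves a ring B polyalkoxyarene; the HFIP-stabilised radical cation is attacked by the other ring B held close by the O–Si–O bridge (at C6', para to the 3'-OBn, on one side and at C2', ortho and para to two OBn groups, on the other), a second oxidation and loss of two protons rearomatise while the cathode evolves H2, and the two (2R,3R) units in the ring set the twist of the new axis by substrate control; the closest known reaction types are the anodic or VOF3-mediated ring closure of dialkoxyaryl/trialkoxyaryl pairs to dibenzocyclooctadienes and anodic arene cross-coupling in HFIP on boron-doped diamond, neither of which has been shown for silyl tethers, 11-membered rings or flavanols.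

**Step 6**
Reactants: 8 macrocyclic biaryl
Product: 10 degalloyl theasinensin F, via silylene-bridged free polyphenol 9 (not isolated)
Conditions: H2 (1 atm), Pd(OH)2/C, THF–MeOH–H2O (10:10:1), no base, rt, 24 h; filter under Ar; Sephadex LH-20
Reagents that add atoms: none
Why: Catalytic hydrogenolysis of nine aryl benzyl ethers and four aryl bromides, followed in the same pot by acid-catalysed solvolysis of the silylene acetal by the HBr released; attack at silicon leaves both C3–O bonds intact and the chroman C2–O1 bond survives these standard catechin debenzylation conditions, so the four stereocentres and the axis are kept.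

**Compound list**
1 | (−)-epicatechin (2R,3R) | Oc1cc(O)c2c(c1)O[C@H](c1cc(O)c(O)cc1)[C@H](O)C2 | starting material
2 | 5,7,3',4'-tetra-O-benzyl-(−)-epicatechin, 3-OH free | c9ccccc9COc1cc(OCc9ccccc9)c2c(c1)O[C@H](c1cc(OCc9ccccc9)c(OCc9ccccc9)cc1)[C@H](O)C2 | intermediate
3 | (−)-epigallocatechin (2R,3R) | Oc1cc(O)c2c(c1)O[C@H](c1cc(O)c(O)c(O)c1)[C@H](O)C2 | starting material
4 | 5,7,3',4',5'-penta-O-benzyl-(−)-epigallocatechin, 3-OH free | c9ccccc9COc1cc(OCc9ccccc9)c2c(c1)O[C@H](c1cc(OCc9ccccc9)c(OCc9ccccc9)c(OCc9ccccc9)c1)[C@H](O)C2 | intermediate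
5 | 3-O-(chlorodiisopropylsilyl) ether of 2 | c9ccccc9COc1cc(OCc9ccccc9)c2c(c1)O[C@H](c1cc(OCc9ccccc9)c(OCc9ccccc9)cc1)[C@H](O[Si](Cl)(C(C)C)C(C)C)C2 | intermediate
6 | diisopropylsilylene-bridged heterodimer of 2 and 4 (O3–Si–O3) | c9ccccc9COc1cc(OCc9ccccc9)c2c(c1)O[C@H](c1cc(OCc9ccccc9)c(OCc9ccccc9)cc1)[C@H](O[Si](C(C)C)(C(C)C)O[C@@H]3Cc4c(OCc9ccccc9)cc(OCc9ccccc9)cc4O[C@@H]3c5cc(OCc9ccccc9)c(OCc9ccccc9)c(OCc9ccccc9)c5)C2 | intermediate
7 | tetrabromide of 6 (Br at C6 and C8 of both rings A) | c9ccccc9COc1c(Br)c(OCc9ccccc9)c2c(c1Br)O[C@H](c1cc(OCc9ccccc9)c(OCc9ccccc9)cc1)[C@H](O[Si](C(C)C)(C(C)C)O[C@@H]3Cc4c(OCc9ccccc9)c(Br)c(OCc9ccccc9)c(Br)c4O[C@@H]3c5cc(OCc9ccccc9)c(OCc9ccccc9)c(OCc9ccccc9)c5)C2 | intermediate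
8 | macrocyclic biaryl (C6'–C2' bond between the rings B, 11-membered silylene-bridged ring) | c9ccccc9COc1c(Br)c(OCc9ccccc9)c2c(c1Br)O[C@H](c1cc(OCc9ccccc9)c(OCc9ccccc9)cc1-c1c([C@H]3Oc4c(Br)c(OCc9ccccc9)c(Br)c(OCc9ccccc9)c4C[C@H]3O6)cc(OCc9ccccc9)c(OCc9ccccc9)c1OCc9ccccc9)[C@H](O[Si]6(C(C)C)C(C)C)C2 | intermediate
9 | silylene-bridged free polyphenol (all Bn and Br removed, O–Si–O bridge still in place) | Oc1cc(O)c2c(c1)O[C@H](c1cc(O)c(O)cc1-c1c([C@H]3Oc4cc(O)cc(O)c4C[C@H]3O6)cc(O)c(O)c1O)[C@H](O[Si]6(C(C)C)C(C)C)C2 | intermediate
10 | degalloyl theasinensin F | Oc1cc(O)c2c(c1)O[C@H](c1cc(O)c(O)cc1-c1c([C@H]3Oc4cc(O)cc(O)c4C[C@H]3O)cc(O)c(O)c1O)[C@H](O)C2 | target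

**Step count**
Total steps: 6. Longest linear sequence: 5 (step 1 or 2, then steps 3, 4, 5 and 6).

**Three steps most likely to fail**

Step 5 (the proposed new step). There are four main risks:
- loss of the benzylic C2–H from the ring B radical cation;
- oxidative debenzylation;
- intermolecular oligomers;
- over-oxidation of 8.

Cyclic voltammetry of 7 should first confirm that ring B oxidises before the dibrominated ring A, which is expected to lie a few tenths of a volt higher.

The fallback uses known chemistry and sets out from 7. N-Iodosuccinimide (2.1 equiv) with catalytic CF3CO2H in CH2Cl2–MeCN at 0 °C places one iodine on each ring B at the two carbons to be joined. This gives the tethered diiodide F1. An intramolecular Ullmann coupling with activated copper powder in DMF at 110 °C then closes the same 11-membered ring. The aryl iodides react while the hindered di-ortho-alkoxy aryl bromides stay intact. The fallback comes back to the route at 8.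

Step 3. The risks are symmetrical silyl acetals from scrambling and a sluggish second substitution between two hindered secondary alcohols.

The fallback sets out from 2. Chlorodiisopropylsilane (iPr2SiHCl) and imidazole in CH2Cl2 give the hydrosilyl ether F2, which can be chromatographed free of any dimer. Catalytic dehydrogenative alcoholysis of its Si–H bond with 4 follows (Rh2(O2CC3F7)4, 1 mol %, CH2Cl2, rt, loss of H2). This forms only the unsymmetrical acetal and comes back to the route at 6.

Step 6. The risks are catalyst poisoning by bromide, incomplete cleavage of the bridge by the released HBr, and handling losses of the air-sensitive polyphenol.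

The fallback sets out from 8 and separates the tasks. HF·pyridine in THF at 0 °C removes the bridge while the molecule is still lipophilic, giving the untethered diol F3, which is purified on silica. A base-buffered hydrogenolysis (H2, Pd(OH)2/C, Et3N, THF–MeOH, rt) then removes benzyl groups and bromines and arrives at 10.

**Further compounds**
F1 | step 5 | tethered diiodide of 7 (iodine at C6' of the epicatechin ring B and at C2' of the epigallocatechin ring B) | c9ccccc9COc1c(Br)c(OCc9ccccc9)c2c(c1Br)O[C@H](c1cc(OCc9ccccc9)c(OCc9ccccc9)cc1I)[C@H](O[Si](C(C)C)(C(C)C)O[C@@H]3Cc4c(OCc9ccccc9)c(Br)c(OCc9ccccc9)c(Br)c4O[C@@H]3c5c(I)c(OCc9ccccc9)c(OCc9ccccc9)c(OCc9ccccc9)c5)C2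
F2 | step 3 | 3-O-(diisopropylsilyl) hydrosilyl ether of 2 | c9ccccc9COc1cc(OCc9ccccc9)c2c(c1)O[C@H](c1cc(OCc9ccccc9)c(OCc9ccccc9)cc1)[C@H](O[SiH](C(C)C)C(C)C)C2
F3 | step 6 | untethered diol (nona-O-benzyl tetrabromo biaryl with both 3-OH free) | c9ccccc9COc1c(Br)c(OCc9ccccc9)c2c(c1Br)O[C@H](c1cc(OCc9ccccc9)c(OCc9ccccc9)cc1-c1c([C@H]3Oc4c(Br)c(OCc9ccccc9)c(Br)c(OCc9ccccc9)c4C[C@H]3O)cc(OCc9ccccc9)c(OCc9ccccc9)c1OCc9ccccc9)[C@H](O)C2
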